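A small charge of Z, 60.0 mM in the cedar run, stopped short: cJ read 23.2 mM at 20 min and 23.0 mM at 28 min, with 37.0 mM of Z, bound forms counted, still in the flask. The ash and oak runs flattened below their charges as well, so I looked for a measure of how far a given charge of Q carries a flask.

| flask | Z | Q | time |
|---|---|---|---|
| ash | 120 mM | 6.00 mM |  |
| cedar | 60.0 mM | 6.00 mM |  |
| oak | 120 mM | 9.00 mM |  |
| elm | 240 mM | 6.00 mM |  |
| larch | 120 mM | 12.0 mM | 28 min |

| run | time / min | [J] / mM |
|---|---|---|
| ash run | 2.1 | 16.0 |
| ash run | 6.5 | 37.9 |
| ash run | 12 | 56.1 |
| ash run | 20 | 65.4 |
| ash run | 28 | 66.3 |
| cedar run | 2.1 | 9.2 |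
| cedar run | 6.5 | 18.6 |
| cedar run | 12 | 21.0 |
| cedar run | 20 | 23.2 |
| cedar run | 28 | 23.0 |
| oak run | 2.1 | 23.7 |
| oak run | 6.5 | 51.1 |
| oak run | 12 | 69.1 |
| oak run | 20 | 76.9 |
| oak run | 28 | 78.0 |
| elm run | 2.1 | 22.9 |
| elm run | 6.5 | 63.1 |
| elm run | 12 | 105.5 |
| elm run | 20 | 144.1 |
| elm run | 28 | 164.3 |

(scatter of a reading: 1 mM)

- Overall: Z -> J, with Q as catalyst.
- Constant volume, constant temperature.
- What is held in complexes is read along with the free species.
- An order is taken over about fifteen percent of the charge, up and down.

1. reaction order in [Q] at the outset, round the charge of the ash run, defined at two percent of the Z turned into J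
2. reaction order in [Z] at the outset, round the charge of the ash run, defined at two percent of the Z turned into J (one fixed amount of J, the same in the runs compared)
3. the cedar run starts with 60.0 mM less of Z than the ash run, and with no J. Compared where both hold the same amount of Z, once fifteen percent of what the cedar run was charged with has turned into J, is the cedar run faster, slower or alike (within a tenth)?
4. J in the larch run at 28 min, as a share of the Z charged
5. which of these the readings show (the loaded catalyst dies / the substrate kills the catalyst / two substrates go astray together / the catalyst dies by itself / the product kills the catalyst)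

The turnover number, cJ per cQ charged at the last reading, fails as that measure, for it was 3.83 in the cedar run and 11.0 in the ash run, larger at the same cQ. The ash run gave 0.00171 mM⁻² for what I call the reach, the rise of the reciprocal of cZ from the charge to the last reading, per unit of cQ charged.

I tested it in two independent ways. The cedar run changes Z, with half the ash charge and the same cQ, and gave 0.00173 mM⁻². The oak run changes Q, with 9.00 mM against 6.00 mM and the same charge of Z, and gave 0.00172 mM⁻². These come from different flasks and agree. The elm run parts from them, lower at 0.00151 mM⁻². The elm run is the one that cheats, since its cJ still climbed 20.2 mM over the last interval, more than the 0.900 mM of the ash run, so its last reading is no stopping point.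

The oak run, with more Q than the ash run, gained 1.10 mM over its last interval, so I took the larch run as stopped by 28 min too. With the ash reach, my own reckoning put cJ in the larch run at 85.4 mM, which is 71.2 % of its charge.

The forecast set the order in Q at 1, the order in Z at 0.55, the cedar run faster, the larch share at 70.5 %, lower than mine, and the verdict the catalyst dies by itself, on this ground: “Decay instead speeds up as Z falls, whatever J is: substrate protects a catalyst dying by itself.”

    Q + Z ⇌ QZ, settled at all times (8.610 L mol⁻¹)
    QZ + Z ⇌ QZ2, settled at all times (28.70 L mol⁻¹)
    QZ2 → J + QZ (2.250 min⁻¹)
    Q → Zu (0.2670 min⁻¹)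

The flask gave an order in Q of 0.97, an order in Z of 0.67, the cedar run faster, a larch share of 71.2 %, and the verdict the catalyst dies by itself. Where both held the same amount of Z, at the point of comparison asked about, the cedar run went at 39 times the rate of the ash run. The reach from the ash run, put to the elm charge, gives cJ 171 mM, and the elm run read 164.3 mM at 28 min, which is 96.1 % of that.

The earlier runs and the new flask were computed from invented constants, noise included.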